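**Plan**

Labdane numbering is used: ring A = C1–C5 and C10; ring B = C5–C10; C17 = carboxyl carbon on C8; C20 = methyl on C10; side chain = C11–C16.
Retrosynthetic cuts, in order: the silylethyl mask on C17; C9–C10 of ring B together with a hydrogen shift from C20 back to C7 (retro-ene); C8=C9 (olefination); C7–C8 (alkylation); C5–C6 (sigmatropic shift).
Enabling feature: in ring B, C9 and C8 are the β- and α-carbons of the C17 carboxyl group. C10 is quaternary, and its methyl C20 can arise from an exocyclic methylene by uptake of one hydrogen atom. C7 carries the hydrogen whose loss restores the C7=C8 enoate. Ring B is therefore a formal Alder-ene adduct of C10=C20 and a C8=C9 enoate.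
Forward order: ring A is bought as 4,4-dimethylcyclohexenone and fitted with C6–C7 and the C10=C20 methylene. C8/C17 are joined by phosphonate alkylation. The intact C9, C11–C16 isobutyrate chain (from geranyl isobutyrate) is joined by a Z-selective olefination. Ring B is closed last by a cobalt-hydride cycloisomerisation, and fluoride frees the acid.
Stereochemistry: a CBS reduction sets one carbinol centre and a suprafacial Johnson–Claisen shift relays it to C5. In the ring closure C5 directs C10 (trans fusion) and the Z-enoate geometry sets C9. The 13E alkene is inherited from geranyl isobutyrate.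

Key step: step 13

Assumption: geranyl isobutyrate is taken as the pure E isomer (free of the neryl ester), so the 13E geometry is inherited unchanged.

**Step 1**
Reactants: 1 4,4-dimethylcyclohex-2-en-1-one
Product: 2 2-iodo-4,4-dimethylcyclohex-2-en-1-one
Conditions: I2, pyridine/CH2Cl2, 0 °C to rt
Reagents that add atoms: iodine, [I][I]
Why: α-Iodination of a cyclic enone by the pyridine addition, iodination and elimination sequence (Baylis–Hillman-type α-halogenation) is a standard reaction that touches only the α-vinylic position and forms no stereocentre.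

**Step 2**
Reactants: 2 2-iodo-4,4-dimethylcyclohex-2-en-1-one
Product: 3 (1R)-2-iodo-4,4-dimethylcyclohex-2-en-1-ol
Conditions: (S)-2-methyl-CBS-oxazaborolidine (10 mol %), BH3·SMe2, THF, −20 °C; aq NH4Cl
Reagents that add atoms: none
Why: Corey–Bakshi–Shibata reduction, in which the iodoalkenyl arm plays the large group and the CH2 arm the small one, so that the (S)-catalyst should deliver hydride to one carbonyl face and give the (R)-carbinol, the only external source of chirality in the route.

**Step 3**
Reactants: 3 (1R)-2-iodo-4,4-dimethylcyclohex-2-en-1-ol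
Product: 5 ethyl 2-[(1S)-2-iodo-6,6-dimethylcyclohex-2-en-1-yl]acetate, via ketene acetal 4 (not isolated)
Conditions: MeC(OEt)3, EtCO2H (cat.), xylene, 140 °C, EtOH distilled off
Reagents that add atoms: triethyl orthoacetate, CC(OCC)(OCC)OCC
Why: Johnson–Claisen rearrangement: acid-catalysed exchange gives ketene acetal 4, whose [3,3]-shift is suprafacial on the ring (the 2-iodo group pushes the C–O bond pseudo-axial as required), so the carbinol configuration is relayed to the new C5–C6 bond on the same face next to the gem-dimethyl carbon and the alkene moves to C1=C10.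

**Step 4**
Reactants: 5 ethyl 2-[(1S)-2-iodo-6,6-dimethylcyclohex-2-en-1-yl]acetate
Product: 6 ethyl 2-[(1S)-6,6-dimethyl-2-(trimethylsilylmethyl)cyclohex-2-en-1-yl]acetate
Conditions: Me3SiCH2MgCl, ZnCl2, THF, 0 °C; then 5, Pd(PPh3)4 (5 mol %), THF, 50 °C
Reagents that add atoms: (trimethylsilyl)methylmagnesium chloride, C[Si](C)(C)C[Mg]Cl
Why: Negishi coupling of an alkenyl iodide with a β-hydrogen-free alkylzinc reagent under zerovalent palladium catalysis proceeds at the C10–I bond only, tolerates the ethyl ester and leaves C5 untouched.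

**Step 5**
Reactants: 6 ethyl 2-[(1S)-6,6-dimethyl-2-(trimethylsilylmethyl)cyclohex-2-en-1-yl]acetate
Product: 7 ethyl 2-[(1S)-2,2-dimethyl-6-methylidenecyclohexyl]acetate
Conditions: BF3·2AcOH, CH2Cl2, −20 to 0 °C; aq NaHCO3
Reagents that add atoms: none
Why: Protodesilylation of an allylsilane (SE2' mechanism): the proton adds at C1, the β-silyl cation loses silicon and the double bond is forced into the exocyclic C10=C20 position, which plain elimination or isomerisation chemistry would not give; C5 is not involved.

**Step 6**
Reactants: 7 ethyl 2-[(1S)-2,2-dimethyl-6-methylidenecyclohexyl]acetate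
Product: 8 2-[(1S)-2,2-dimethyl-6-methylidenecyclohexyl]ethan-1-ol
Conditions: LiAlH4, Et2O, 0 °C
Reagents that add atoms: none
Why: Standard hydride reduction of an ester to the primary alcohol, to which an isolated 1,1-disubstituted alkene is inert.

**Step 7**
Reactants: 8 2-[(1S)-2,2-dimethyl-6-methylidenecyclohexyl]ethan-1-ol
Product: 9 (2S)-2-(2-iodoethyl)-1,1-dimethyl-3-methylidenecyclohexane
Conditions: I2, PPh3, imidazole, CH2Cl2, 0 °C
Reagents that add atoms: iodine, [I][I]
Why: Appel-type iodination (SN2 displacement of the alkoxyphosphonium ion by iodide) at an unhindered primary carbon under near-neutral conditions that spare the acid-sensitive exocyclic alkene.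

**Step 8**
Reactants: 10 2-(trimethylsilyl)ethanol
Product: 11 2-(trimethylsilyl)ethyl bromoacetate
Conditions: BrCH2COBr, pyridine, CH2Cl2, 0 °C
Reagents that add atoms: bromoacetyl bromide, O=C(Br)CBr
Why: Simple O-acylation of a primary alcohol with an acid bromide; the 2-(trimethylsilyl)ethyl group is chosen because it can later be removed by fluoride without touching the isobutyrate.

**Step 9**
Reactants: 11 2-(trimethylsilyl)ethyl bromoacetate
Product: 12 2-(trimethylsilyl)ethyl 2-(diphenoxyphosphoryl)acetate
Conditions: (PhO)2P(O)H, Et3N, CH2Cl2, 0 °C to rt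
Reagents that add atoms: diphenyl phosphite, O=[PH](Oc1ccccc1)Oc1ccccc1
Why: Michaelis–Becker-type P-alkylation of the diaryl phosphite anion with an α-bromo ester, the usual access to the diaryl phosphonoacetates used for Z-selective Horner–Wadsworth–Emmons reactions.

**Step 10**
Reactants: 12 2-(trimethylsilyl)ethyl 2-(diphenoxyphosphoryl)acetate; 9 (2S)-2-(2-iodoethyl)-1,1-dimethyl-3-methylidenecyclohexane
Product: 13 2-(trimethylsilyl)ethyl 2-(diphenoxyphosphoryl)-4-[(1S)-2,2-dimethyl-6-methylidenecyclohexyl]butanoate (both epimers at C2 of the butanoate)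
Conditions: NaH, DMSO, rt; then 9, 50 °C
Reagents that add atoms: none
Why: SN2 alkylation of the stabilised phosphonoacetate carbanion with a primary iodide joins C7 to C8; the new centre at C8 forms as a mixture of epimers, which is of no consequence because it becomes sp2 in step 12.

**Step 11**
Reactants: 14 geranyl isobutyrate, (2E)-3,7-dimethylocta-2,6-dien-1-yl 2-methylpropanoate
Product: 16 (2E)-3-methyl-6-oxohex-2-en-1-yl 2-methylpropanoate, via secondary ozonide 15 (not isolated)
Conditions: O3 (1 equiv), CH2Cl2, −78 °C; then Me2S, −78 °C to rt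
Reagents that add atoms: ozone, [O-][O+]=O
Why: Chemoselective ozonolysis: the electron-rich isopropylidene alkene reacts much faster than the alkene deactivated by the allylic acyloxy group, so one equivalent of ozone cuts off acetone and leaves the E-alkene and the isobutyrate in place.

**Step 12**
Reactants: 13 2-(trimethylsilyl)ethyl 2-(diphenoxyphosphoryl)-4-[(1S)-2,2-dimethyl-6-methylidenecyclohexyl]butanoate; 16 (2E)-3-methyl-6-oxohex-2-en-1-yl 2-methylpropanoate
Product: 17 2-(trimethylsilyl)ethyl (2Z,6E)-2-{2-[(1S)-2,2-dimethyl-6-methylidenecyclohexyl]ethyl}-6-methyl-8-(2-methylpropanoyloxy)octa-2,6-dienoate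
Conditions: NaH, THF, 0 °C; then 16, −78 to 0 °C
Reagents that add atoms: none
Why: Z-selective Horner–Wadsworth–Emmons reaction of an α-substituted diaryl phosphonoacetate: fast, irreversible collapse of the kinetically favoured adduct places C11 cis to the ester and trans to C7, the geometry that step 13 translates into the C9 configuration, and the low temperature spares the isobutyrate.

**Step 13**
Reactants: 17 2-(trimethylsilyl)ethyl (2Z,6E)-2-{2-[(1S)-2,2-dimethyl-6-methylidenecyclohexyl]ethyl}-6-methyl-8-(2-methylpropanoyloxy)octa-2,6-dienoate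
Product: 20 2-(trimethylsilyl)ethyl (1R,4aS,8aS)-5,5,8a-trimethyl-1-[(3E)-3-methyl-5-(2-methylpropanoyloxy)pent-3-en-1-yl]-1,4,4a,5,6,7,8,8a-octahydronaphthalene-2-carboxylate, via C10 tertiary radical 18 (not isolated), via C8 ester radical 19 (not isolated)
Conditions: chloro[N,N'-bis(3,5-di-tert-butylsalicylidene)-1,2-cyclohexanediaminato]cobalt, C36H52ClCoN2O2 (5 mol %), PhSiH3 (10 mol %), degassed benzene (0.01 M), argon, 22 °C
Reagents that add atoms: none
Why: Proposed new method: the cobalt hydride (trivalent cobalt) formed from the chloride and PhSiH3 should pass a hydrogen atom to the unhindered CH2 terminus C20 of the 1,1-disubstituted alkene, which turns C20 into the angular methyl group and leaves the nucleophilic tertiary radical 18 at C10; 18 adds to C9, the β-carbon of the C17 enoate, and the ester-stabilised tertiary radical 19 at C8 hands the axial hydrogen of C7 back to divalent cobalt, which regenerates the hydride and makes the whole event an isomerisation, a stepwise formal Alder-ene reaction. The closest known reaction types are the cobalt-salen/silane cycloisomerisation of unactivated dienes, the metal-hydride-initiated Giese cyclisation of alkenes onto enoates and catalytic chain transfer in methacrylate polymerisation, where divalent cobalt abstracts a β-hydrogen from just this kind of tertiary α-ester radical; what has not been shown is their combination in an endo closure onto a trisubstituted enoate. Ring B closes in the 6-endo-trig mode, preferred over 5-exo attack because C8 is fully substituted and polarity-mismatched whereas C9 is the electrophilic, less substituted terminus. C10 is controlled by the resident C5 stereocentre: in the chair-like transition state the C5–C6 tether is equatorial on ring A and C9 bonds to the equatorial lobe of the radical, so C20 ends axial and anti to H5 (trans-decalin), as in radical polyene bicyclisations that pass through the same type of radical. C9 is controlled by the Z geometry of the enoate, which holds C11 anti to C7 and hence pseudo-equatorial, with H9 axial and anti to C20. The step needs chemoselective hydrogen-atom transfer to C10=C20 in the presence of C13=C14 and C8=C9, secured by the much higher reactivity of 1,1-disubstituted over trisubstituted alkenes towards the bulky hydride, and hydrogen abstraction at C7 rather than C9, secured by the shielding of H9 by C10, C11 and the salen ligand, while the low catalyst concentration keeps return of a C1 hydrogen (alkene migration into ring A) slower than cyclisation.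

**Step 14**
Reactants: 20 2-(trimethylsilyl)ethyl (1R,4aS,8aS)-5,5,8a-trimethyl-1-[(3E)-3-methyl-5-(2-methylpropanoyloxy)pent-3-en-1-yl]-1,4,4a,5,6,7,8,8a-octahydronaphthalene-2-carboxylate
Product: 21 (1R,4aS,8aS)-5,5,8a-trimethyl-1-[(3E)-3-methyl-5-(2-methylpropanoyloxy)pent-3-en-1-yl]-1,4,4a,5,6,7,8,8a-octahydronaphthalene-2-carboxylic acid (CNP0191003.1)
Conditions: Bu4NF, THF, 0 °C to rt; then 0.5 M HCl (work-up)
Reagents that add atoms: none
Why: Fluoride-induced fragmentation of a 2-(trimethylsilyl)ethyl ester (attack at silicon, loss of ethene) does not depend on access to the hindered C17 carbonyl and leaves the allylic isobutyrate, both alkenes and all three stereocentres untouched.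

**Compound list**

1 | 4,4-dimethylcyclohex-2-en-1-one | CC1(C)CCC(=O)C=C1 | starting material
2 | 2-iodo-4,4-dimethylcyclohex-2-en-1-one | IC1=CC(C)(C)CCC1=O | intermediate
3 | (1R)-2-iodo-4,4-dimethylcyclohex-2-en-1-ol | O[C@@H]1CCC(C)(C)C=C1I | intermediate
4 | 1-ethoxyvinyl (1R)-2-iodo-4,4-dimethylcyclohex-2-en-1-yl ether (mixed ketene acetal, not isolated) | C=C(OCC)O[C@@H]1CCC(C)(C)C=C1I | intermediate
5 | ethyl 2-[(1S)-2-iodo-6,6-dimethylcyclohex-2-en-1-yl]acetate | IC1=CCCC(C)(C)[C@@H]1CC(=O)OCC | intermediate
6 | ethyl 2-[(1S)-6,6-dimethyl-2-(trimethylsilylmethyl)cyclohex-2-en-1-yl]acetate | CCOC(=O)C[C@@H]1C(C[Si](C)(C)C)=CCCC1(C)C | intermediate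
7 | ethyl 2-[(1S)-2,2-dimethyl-6-methylidenecyclohexyl]acetate | CCOC(=O)C[C@@H]1C(=C)CCCC1(C)C | intermediate
8 | 2-[(1S)-2,2-dimethyl-6-methylidenecyclohexyl]ethan-1-ol | OCC[C@@H]1C(=C)CCCC1(C)C | intermediate
9 | (2S)-2-(2-iodoethyl)-1,1-dimethyl-3-methylidenecyclohexane | ICC[C@@H]1C(=C)CCCC1(C)C | intermediate
10 | 2-(trimethylsilyl)ethanol | C[Si](C)(C)CCO | starting material
11 | 2-(trimethylsilyl)ethyl bromoacetate | C[Si](C)(C)CCOC(=O)CBr | intermediate
12 | 2-(trimethylsilyl)ethyl 2-(diphenoxyphosphoryl)acetate | C[Si](C)(C)CCOC(=O)CP(=O)(Oc1ccccc1)Oc1ccccc1 | intermediate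
13 | 2-(trimethylsilyl)ethyl 2-(diphenoxyphosphoryl)-4-[(1S)-2,2-dimethyl-6-methylidenecyclohexyl]butanoate (epimers at the phosphonate carbon) | C[Si](C)(C)CCOC(=O)C(CC[C@@H]1C(=C)CCCC1(C)C)P(=O)(Oc1ccccc1)Oc1ccccc1 | intermediate
14 | geranyl isobutyrate, (2E)-3,7-dimethylocta-2,6-dien-1-yl 2-methylpropanoate | CC(C)=CCC/C(C)=C/COC(=O)C(C)C | starting material
15 | secondary ozonide of the 6,7-alkene of 14 (1,2,4-trioxolane, not isolated) | CC1(C)OOC(CC/C(C)=C/COC(=O)C(C)C)O1 | intermediate
16 | (2E)-3-methyl-6-oxohex-2-en-1-yl 2-methylpropanoate | O=CCC/C(C)=C/COC(=O)C(C)C | intermediate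
17 | 2-(trimethylsilyl)ethyl (2Z,6E)-2-{2-[(1S)-2,2-dimethyl-6-methylidenecyclohexyl]ethyl}-6-methyl-8-(2-methylpropanoyloxy)octa-2,6-dienoate | C[Si](C)(C)CCOC(=O)/C(CC[C@@H]1C(=C)CCCC1(C)C)=C\CC/C(C)=C/COC(=O)C(C)C | intermediate
18 | C10 tertiary radical (17 after uptake of a hydrogen atom at C20, not isolated) | C[Si](C)(C)CCOC(=O)/C(CC[C@@H]1[C](C)CCCC1(C)C)=C\CC/C(C)=C/COC(=O)C(C)C | intermediate
19 | C8 ester radical (bicyclic, after C9–C10 bond formation, not isolated) | C/C(=C\COC(=O)C(C)C)CC[C@H]1[C](C(=O)OCC[Si](C)(C)C)CC[C@H]2C(C)(C)CCC[C@]12C | intermediate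
20 | 2-(trimethylsilyl)ethyl (1R,4aS,8aS)-5,5,8a-trimethyl-1-[(3E)-3-methyl-5-(2-methylpropanoyloxy)pent-3-en-1-yl]-1,4,4a,5,6,7,8,8a-octahydronaphthalene-2-carboxylate | C/C(=C\COC(=O)C(C)C)CC[C@H]1C(C(=O)OCC[Si](C)(C)C)=CC[C@H]2C(C)(C)CCC[C@]12C | intermediate
21 | (1R,4aS,8aS)-5,5,8a-trimethyl-1-[(3E)-3-methyl-5-(2-methylpropanoyloxy)pent-3-en-1-yl]-1,4,4a,5,6,7,8,8a-octahydronaphthalene-2-carboxylic acid | C/C(=C\COC(=O)C(C)C)CC[C@H]1C(C(=O)O)=CC[C@H]2C(C)(C)CCC[C@]12C | target

**Step count**

Total step count: 14.
Longest linear sequence: 11 steps (steps 1–7, 10, 12, 13, 14).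

**Steps most likely to fail**

**1. Step 13.** Divalent cobalt may take a hydrogen from C1 of the first radical faster than the radical cyclises, which moves the exocyclic alkene into ring A. At the end of the sequence, hydrogen abstraction may occur at C9 instead of C7. The fallback sets out from 17 and comes back at 20. It makes the radical irreversibly and installs the alkene afterwards by known steps.
- Fe(acac)3 and PhSiH3 in EtOH at 60 °C (reductive hydrogen-atom-transfer Giese cyclisation) should give the saturated bicyclic ester F1 as C8 epimers.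
- K2CO3 in MeOH removes the isobutyrate to give the hydroxy ester F2, so that only one enolisable ester is left.
- LDA (2.2 equiv) and PhSeBr in THF at −78 °C give the α-phenylselanyl ester F3.
- H2O2 and pyridine in CH2Cl2 at 0 °C trigger selenoxide syn-elimination to the hydroxy enoate F4.
- Isobutyryl chloride, pyridine and DMAP put the ester back and deliver 20.

**2. Step 5.** The acid may re-protonate the new exocyclic alkene. This would cause migration of the double bond into ring A or capture of the C10 cation by the ester. The fallback sets out from 5 and comes back at 7. It replaces the proton by a hydride delivered under neutral conditions.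
- Stille coupling of 5 with Bu3SnCH2OH (Pd(PPh3)4, dioxane, 90 °C) gives the allylic alcohol F5.
- Methyl chloroformate and pyridine give the allylic carbonate F6.
- Palladium-catalysed formate hydrogenolysis (Pd2(dba)3, PBu3, HCO2H, Et3N, THF, rt) delivers hydride to the more substituted allyl terminus C1 and should give 7.

**3. Step 12.** Z selectivity may erode and addition may be slow, because the phosphonate carries a long α-branch. The fallback sets out from 12, 16 and 9 and comes back at 17. It fixes the geometry on a small alkene first and joins C7–C8 afterwards with retention.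
- NaH and N-bromosuccinimide convert 12 into the bromophosphonate F7.
- The Horner–Wadsworth–Emmons reaction of F7 with 16 (NaH, THF, −78 °C) gives the (E)-α-bromo enoate F8, in which C11 is already cis to the ester.
- Zinc dust and LiCl in THF convert 9 into the alkylzinc iodide F9.
- Negishi coupling of F8 with F9 (PdCl2(dppf), THF, rt) gives 17.

**Further compounds**

F1 | step 13 | 2-(trimethylsilyl)ethyl (1S,4aS,8aR)-5,5,8a-trimethyl-1-[(3E)-3-methyl-5-(2-methylpropanoyloxy)pent-3-en-1-yl]decahydronaphthalene-2-carboxylate (C2 epimers) | C/C(=C\COC(=O)C(C)C)CC[C@H]1C(C(=O)OCC[Si](C)(C)C)CC[C@H]2C(C)(C)CCC[C@]12C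
F2 | step 13 | 2-(trimethylsilyl)ethyl (1S,4aS,8aR)-1-[(3E)-5-hydroxy-3-methylpent-3-en-1-yl]-5,5,8a-trimethyldecahydronaphthalene-2-carboxylate (C2 epimers) | C/C(=C\CO)CC[C@H]1C(C(=O)OCC[Si](C)(C)C)CC[C@H]2C(C)(C)CCC[C@]12C
F3 | step 13 | 2-(trimethylsilyl)ethyl (1R,4aS,8aS)-1-[(3E)-5-hydroxy-3-methylpent-3-en-1-yl]-5,5,8a-trimethyl-2-(phenylselanyl)decahydronaphthalene-2-carboxylate | C/C(=C\CO)CC[C@H]1C([Se]c3ccccc3)(C(=O)OCC[Si](C)(C)C)CC[C@H]2C(C)(C)CCC[C@]12C
F4 | step 13 | 2-(trimethylsilyl)ethyl (1R,4aS,8aS)-1-[(3E)-5-hydroxy-3-methylpent-3-en-1-yl]-5,5,8a-trimethyl-1,4,4a,5,6,7,8,8a-octahydronaphthalene-2-carboxylate | C/C(=C\CO)CC[C@H]1C(C(=O)OCC[Si](C)(C)C)=CC[C@H]2C(C)(C)CCC[C@]12C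
F5 | step 5 | ethyl 2-[(1S)-2-(hydroxymethyl)-6,6-dimethylcyclohex-2-en-1-yl]acetate | CCOC(=O)C[C@@H]1C(CO)=CCCC1(C)C
F6 | step 5 | ethyl 2-[(1S)-2-(methoxycarbonyloxymethyl)-6,6-dimethylcyclohex-2-en-1-yl]acetate | CCOC(=O)C[C@@H]1C(COC(=O)OC)=CCCC1(C)C
F7 | step 12 | 2-(trimethylsilyl)ethyl 2-bromo-2-(diphenoxyphosphoryl)acetate | C[Si](C)(C)CCOC(=O)C(Br)P(=O)(Oc1ccccc1)Oc1ccccc1
F8 | step 12 | 2-(trimethylsilyl)ethyl (2E,6E)-2-bromo-6-methyl-8-(2-methylpropanoyloxy)octa-2,6-dienoate | C[Si](C)(C)CCOC(=O)/C(Br)=C\CC/C(C)=C/COC(=O)C(C)C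
F9 | step 12 | {2-[(1S)-2,2-dimethyl-6-methylidenecyclohexyl]ethyl}zinc iodide | I[Zn]CC[C@@H]1C(=C)CCCC1(C)C
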